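## Analysis of the target

Target 15 is a 3,8''-linked biflavanone. Unit 1 is an eriodictyol-type flavanone (phloroglucinol ring A, pyranone ring C, catechol ring B on C2). Unit 2 is (2S)-naringenin (benzo ring D, pyranone ring E, 4-hydroxyphenyl ring F; doubly primed locants for rings D and E, triply primed for ring F). The units are joined by one bond from C3 of ring C to C8'' of ring D. There are three stereocentres: C2 (R), C3 (R) and C2'' (S). On ring C the hydrogens at C2 and C3 are cis, so the two aryl groups sit on the same face; this is the less stable arrangement, and C2'' is remote from both centres. The sensitive groups are seven phenols (one catechol), two β-aryloxy ketones that open in base by enolisation and elimination or through a quinone methide where a para-hydroxyphenyl group is present, and the C3–H, which is α to the C4 carbonyl and benzylic, so that base turns cis into trans. The hard points are the crowded C3–C8'' bond between a tertiary carbon and an arene carbon with two ortho oxygens, the choice of C8'' over C6'', the cis ring fusion pattern, and the configuration of C2/C3 relative to C2''. The strategy rests on one feature: C3 and C2 are the α- and β-carbons of a 2'-hydroxychalcone carrying a 4-hydroxyl on ring B. Oxidation of that phenol puts radical character on the α-carbon and turns the β-carbon into a quinone methide carbon that the 2'-oxygen can close on, while C8'' is an electron-rich CH of ring D para to the 5''-hydroxyl.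

## Retrosynthetic reasoning

**15 ⇒ 14.** The six O–benzyl bonds are cut last. Free phenols, above all the catechol, would not survive the oxidant of the key step or the base of the C3 correction. Neutral hydrogenolysis is the one global deprotection that leaves a cis-2,3 flavanone alone, so benzyl is the only protecting group used.

**14 ⇒ 12 (through enolate 13).** No skeletal bond is cut; only C3 is changed. The cis arrangement of 15 is not what a quinone methide closure delivers and not what equilibration gives, so 14 is traced back to its 2,3-trans epimer 12. The forward step has to make C3 planar (enolate 13) and return the proton from the face opposite to the C2 aryl group, without opening ring C or ring E.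

**12 ⇒ 11.** The O4'–benzyl bond is cut. The free 4'-hydroxyl of 11 is what remains of the phenol that is oxidised in the key step. It must be capped before 13 is formed, because a phenoxide para to C2 would open ring C through a quinone methide.

**11 ⇒ 7 + 9 (through quinone methide 10).** C3–C8'' and O1–C2 are cut together, opening ring C. These are the two bonds that oxidation of one phenol can make in a single operation; every other cut at ring C leaves C3–C8'' to be built by several steps of carbonyl chemistry on a crowded ring. The gain is two halves of similar size, each a lightly protected flavonoid precursor, with C2'' taken from the chiral pool. The forward reaction must oxidise only the 4-hydroxyl of 7, join its α-carbon to C8'' of 9 rather than to C6'' or to a second molecule of 7, and close on the β-carbon with the 2'-oxygen only. Two design choices serve this: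
- Both O7'' and O4''' of 9 are benzylated. A partner with free O7'' and only O4''' benzylated was set aside: it cannot be made by direct benzylation of 8 (O7 is the most acidic and reacts first), and it would offer the quinone methide a five-ring closure by O7''.
- The expected product is taken as the 2,3-trans isomer 11, not the cis isomer, for the reason given under step 7.

**7 ⇒ 6 ⇒ 2 + 5.** The Cα=Cβ bond is cut as an aldol condensation. The 4-oxygen must be masked during the condensation, since a phenoxide para to the formyl group would deactivate it. The mask is an acetal so that it comes off without touching benzyl ethers.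

**5 ⇒ 4 ⇒ 3.** Two O-alkyl bonds are cut in the order set by acidity: the 4-hydroxyl of 3 (para to the formyl group) takes the temporary acetal first, the 3-hydroxyl is then benzylated.

**2 ⇒ 1.** Two O–benzyl bonds are cut; the hydroxyl chelated to the acetyl group stays free and becomes O1 of ring C.

**9 ⇒ 8.** Two O–benzyl bonds are cut. The forward etherification has to be run without base so that C2'' keeps its S configuration.

## Alternatives that were turned down

**Alternative 1:** Both bonds at C3 are cut (C3–C8'' and C2–C3). C3 becomes the carbene carbon of diazoketone A1 (ring A and C4), C8''–H comes from (2S)-tri-O-benzylnaringenin A2, and C2 with ring B from 3,4-bis(benzyloxy)benzaldehyde A3.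
- Forward: Rh2(OAc)4 turns A1 into a rhodium carbene, C8'' of A2 attacks it, and the zwitterion is intercepted by A3 under a chiral phosphoric acid, 3,3'-bis(2,4,6-triisopropylphenyl)-1,1'-binaphthyl-2,2'-diyl hydrogen phosphate (with the enantiomer chosen for the drawn configuration), before the proton shift. This gives anti-aldol A4. Ring C would be closed after removal of one silyl group by an intramolecular Mitsunobu etherification with inversion at C2, which converts anti into cis.
- For it: three fragments are joined in one operation, and a catalyst addresses both new centres. On stereocontrol it is stronger than the chosen route, which has no control over the C3 face in the coupling and corrects C3 afterwards.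
- Against it: interception of such zwitterions by aldehydes is established for indoles and dialkylanilines, not for an acyl-substituted trialkoxybenzene whose reacting carbon has two ortho substituents. The plain proton shift, attack on rings B and F, and insertion into benzylic ether C–H bonds compete. C8'' versus C6'' is as open as in the chosen route. Ring C is not closed by the key step, and its closure is a substitution at a carbinol carbon para to an alkoxy group, which tends to ionise and lose configuration. Silyl and benzyl ethers must be differentiated on ring A.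
- Comparison: diazoketone synthesis, coupling, desilylation, closure and two kinds of deprotection stand against one oxidative operation from 7 and 9. The chosen route gives up stereocontrol in the C–C coupling for this brevity and a single protecting group.

**Alternative 2:** Only C2–C3 is cut. C3 is the diazo carbon of α-aryl-α-diazoketone A5, which already contains the C3–C8'' bond and carries three 3,4-bis(benzyloxy)benzyl ethers on ring A, one of which supplies C2 and ring B.
- Forward: Rh2(S-PTTL)4 (dirhodium tetrakis[N-phthaloyl-(S)-tert-leucinate]) forms the carbene, which inserts into a benzylic C–H bond of an ortho ether and closes ring C, giving A6.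
- For it: insertion next to an ether oxygen is a known route to chromanones and gives the cis isomer under kinetic control, with the catalyst setting the absolute sense. On the cis geometry it is clearly stronger than the chosen route, where the closure gives trans and an extra step is needed.
- Against it: the hardest bond, C3–C8'', is not made by the key step. A deoxybenzoin must first be built on ring D and then subjected to diazo transfer. The carbene bears a 2,6-dioxygenated aryl group twisted out of conjugation, so insertion competes with attack on the many electron-rich rings. Two of the three large benzyl-type groups on ring A are spent as protecting groups. The silyl ethers of unit 2 need a second deprotection with fluoride, which is basic towards a cis ketone.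
- Comparison: longer and heavier; it buys cis selectivity. The chosen route offers a direct attack on C3–C8'' from two flavonoid-sized halves.

**Alternative 3:** O1–C2 and O1''–C2'' are cut, opening both pyranone rings to bis-chalcone A7, an α-aryl chalcone whose aryl group is ring D of a second 2'-hydroxychalcone.
- Forward: a bifunctional thiourea, 1-[3,5-bis(trifluoromethyl)phenyl]-3-(6'-methoxycinchonan-9-yl)thiourea as the pseudoenantiomer (9-epi-quinidine or 9-epi-quinine series) that leads to the drawn product, promotes both oxa-Michael additions, and C3 is set by protonation of the enol, giving A8.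
- For it: asymmetric oxa-Michael closure of 2'-hydroxychalcones is a known reaction type and needs no oxidant. The position of the link on ring D is fixed by construction, so on regiochemistry it is stronger than the chosen route. Kinetic protonation at C3 can give cis.
- Against it: C3–C8'' again has to be made beforehand as the Cα–aryl bond of a deoxybenzoin on a fully substituted ring. Naringenin 8 cannot be used, so C2'' also depends on the catalyst. Ring E needs the spatial sense of a (2S)-flavanone and ring C that of a (2R)-flavanone, so one catalyst would have to add to opposite faces of two similar enones. An α-aryl chalcone without an activating ester is a hindered, weak acceptor. Closure and protonation under a basic catalyst are reversible, which lets C3 drift to trans.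
- Comparison: more steps before the key step and a mismatched double closure. The chosen route takes C2'' from 8 and forms ring C together with the C–C bond.

Key step: step 7

Remark on the chemistry: the target is taken exactly as drawn, with H2 and H3 of ring C cis ((2R,3R), 2''S); (2S)-naringenin of high enantiomeric purity is assumed as starting material.

## Route

Step 1
Reactants: 1 2,4,6-trihydroxyacetophenone
Product: 2 1-[2,4-bis(benzyloxy)-6-hydroxyphenyl]ethanone
Conditions: BnBr (2.1 equiv), K2CO3, DMF, rt
Reagents that add atoms: benzyl bromide, BrCc1ccccc1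
Why: Williamson etherification; the two hydroxyls not held in the hydrogen bond to the acetyl group are alkylated and the chelated one is left free for the later ring closure.

Step 2
Reactants: 3 3,4-dihydroxybenzaldehyde
Product: 4 3-hydroxy-4-(methoxymethoxy)benzaldehyde
Conditions: MOMCl (1.05 equiv), K2CO3 (1.1 equiv), acetone, 0 °C to rt
Reagents that add atoms: chloromethyl methyl ether, COCCl
Why: The 4-hydroxyl, para to the formyl group, is the more acidic one; with one equivalent of weak base only its phenoxide forms and is alkylated (regioselective O-alkylation to the acetal).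

Step 3
Reactants: 4 3-hydroxy-4-(methoxymethoxy)benzaldehyde
Product: 5 3-(benzyloxy)-4-(methoxymethoxy)benzaldehyde
Conditions: BnBr (1.2 equiv), K2CO3, DMF, rt
Reagents that add atoms: benzyl bromide, BrCc1ccccc1
Why: Williamson etherification of the only remaining phenol; the acetal is stable to base.

Step 4
Reactants: 2 1-[2,4-bis(benzyloxy)-6-hydroxyphenyl]ethanone; 5 3-(benzyloxy)-4-(methoxymethoxy)benzaldehyde
Product: 6 (E)-1-[2,4-bis(benzyloxy)-6-hydroxyphenyl]-3-[3-(benzyloxy)-4-(methoxymethoxy)phenyl]prop-2-en-1-one
Conditions: KOH (50% aq.), EtOH/THF, rt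
Reagents that add atoms: none
Why: Claisen–Schmidt condensation; dehydration of the aldol by the E1cB path gives the conjugated E enone, the masked 4-oxygen keeps the aldehyde electrophilic, and in strong base the 2'-phenoxide chalcone does not close to the flavanone.

Step 5
Reactants: 6 (E)-1-[2,4-bis(benzyloxy)-6-hydroxyphenyl]-3-[3-(benzyloxy)-4-(methoxymethoxy)phenyl]prop-2-en-1-one
Product: 7 (E)-1-[2,4-bis(benzyloxy)-6-hydroxyphenyl]-3-[3-(benzyloxy)-4-hydroxyphenyl]prop-2-en-1-one
Conditions: conc. HCl (3 equiv), MeOH/THF 1:1, rt
Reagents that add atoms: none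
Why: Acid-catalysed cleavage of the methoxymethyl acetal with transfer of the methylene to methanol; aryl benzyl ethers are untouched, and room temperature keeps the acid-catalysed oxa-Michael closure of the 2'-hydroxychalcone slow.

Step 6
Reactants: 8 (2S)-naringenin
Product: 9 (2S)-7-(benzyloxy)-2-[4-(benzyloxy)phenyl]-5-hydroxychroman-4-one
Conditions: BnOH (2.3 equiv), PPh3 (2.4 equiv), DIAD (2.4 equiv), THF, 0 °C to rt
Reagents that add atoms: benzyl alcohol, OCc1ccccc1
Why: Mitsunobu etherification of the two acidic phenols (O7 first, then O4'); the chelated 5-hydroxyl does not react. No free base is present, so neither the enolate nor the quinone methide route to ring opening operates and C2 should stay S (to be checked by chiral HPLC).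

Step 7
Reactants: 7 (E)-1-[2,4-bis(benzyloxy)-6-hydroxyphenyl]-3-[3-(benzyloxy)-4-hydroxyphenyl]prop-2-en-1-one; 9 (2S)-7-(benzyloxy)-2-[4-(benzyloxy)phenyl]-5-hydroxychroman-4-one
Product: 11 (2R,3S)-5,7-bis(benzyloxy)-2-[3-(benzyloxy)-4-hydroxyphenyl]-3-{(2S)-7-(benzyloxy)-2-[4-(benzyloxy)phenyl]-5-hydroxy-4-oxochroman-8-yl}chroman-4-one (2,3-trans), via quinone methide 10 (not isolated)
Conditions: Ag2O (1.5 equiv), 9 (3 equiv), CH2Cl2/acetone, rt, dark, 7 added over 8 h; preparative HPLC
Reagents that add atoms: none
Why: Proposed new method: Ag2O oxidises the only easily oxidised phenol present, the guaiacyl-type 4-hydroxyl of 7 (the 2'- and 5''-hydroxyls are chelated to carbonyl groups and every other oxygen is benzylated), to a phenoxyl radical whose spin reaches the α-carbon through ring B as in ferulate and coniferyl radicals; this electrophilic α-keto radical site bonds to C8'' of 9, the carbon para to the free 5''-hydroxyl and ortho to two ether oxygens, and loss of a second electron and a proton to monovalent silver restores ring D and leaves quinone methide 10. The closest known reaction type is the 8–5' dehydrodimerisation of 4-hydroxycinnamyl phenols by Ag2O or oxidase enzymes to phenylcoumarans, where a quinone methide is likewise trapped by a neighbouring phenol; new here are the cross-coupling with an arene that is not itself readily oxidised and the six-ring trapping. Ring C closes by 6-exo-trig addition of the 2'-hydroxyl to the exocyclic quinone methide carbon (C2), which rearomatises ring B; the 5-exo closure to a dihydrobenzofuran is excluded because O7'' is benzylated. C3 is set in the C–C bond formation with no control from the remote C2'' centre, so both C3 epimers are expected. C2 is set in the closure relative to C3: allylic 1,3-strain holds H3 in the plane of the quinone methide and the tethered oxygen attacks from the face that carries C4, which places the two aryl groups trans. The step needs oxidation of one phenol only (secured by the substitution pattern), cross- over homo-coupling (helped only by excess 9 and slow addition of 7), C8'' over C6'' (favoured by the para relation to the 5''-hydroxyl, not secured) and the 2R configuration (not secured; 11 is separated from its (2S,3R) diastereomer). The cis relation of the target is therefore not expected here and is installed at C3 in step 9.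

Step 8
Reactants: 11 (2R,3S)-5,7-bis(benzyloxy)-2-[3-(benzyloxy)-4-hydroxyphenyl]-3-{(2S)-7-(benzyloxy)-2-[4-(benzyloxy)phenyl]-5-hydroxy-4-oxochroman-8-yl}chroman-4-one
Product: 12 (2R,3S)-5,7-bis(benzyloxy)-2-[3,4-bis(benzyloxy)phenyl]-3-{(2S)-7-(benzyloxy)-2-[4-(benzyloxy)phenyl]-5-hydroxy-4-oxochroman-8-yl}chroman-4-one (2,3-trans)
Conditions: BnOH (1.3 equiv), PPh3, DIAD, THF, 0 °C to rt
Reagents that add atoms: benzyl alcohol, OCc1ccccc1
Why: Mitsunobu etherification of the 4'-hydroxyl; the chelated 5''-hydroxyl is inert. Capping O4' removes the phenoxide that would open ring C through a quinone methide in the next step, and the neutral conditions do not enolise either ketone.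

Step 9
Reactants: 12 (2R,3S)-5,7-bis(benzyloxy)-2-[3,4-bis(benzyloxy)phenyl]-3-{(2S)-7-(benzyloxy)-2-[4-(benzyloxy)phenyl]-5-hydroxy-4-oxochroman-8-yl}chroman-4-one
Product: 14 (2R,3R)-5,7-bis(benzyloxy)-2-[3,4-bis(benzyloxy)phenyl]-3-{(2S)-7-(benzyloxy)-2-[4-(benzyloxy)phenyl]-5-hydroxy-4-oxochroman-8-yl}chroman-4-one (2,3-cis), via dilithium enolate 13 (not isolated)
Conditions: LiN(SiMe3)2 (2.3 equiv), THF, −78 °C; then AcOH (excess) in THF, −78 °C
Reagents that add atoms: none
Why: Deprotonation of the 5''-hydroxyl and of the axial, doubly activated C3–H gives 13, in which C3 is planar and the lithium 5''-phenoxide deactivates the ketone of ring E towards enolisation. Allylic strain with the aryl group on C3 forces the C2 aryl group pseudo-axial, so the proton enters C3 from the opposite face and the two aryl groups end up cis (diastereoselective kinetic protonation of an enolate); C2 and C2'' are not touched and C3 becomes R.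

Step 10
Reactants: 14 (2R,3R)-5,7-bis(benzyloxy)-2-[3,4-bis(benzyloxy)phenyl]-3-{(2S)-7-(benzyloxy)-2-[4-(benzyloxy)phenyl]-5-hydroxy-4-oxochroman-8-yl}chroman-4-one
Product: 15 (2R,3R)-2-(3,4-dihydroxyphenyl)-5,7-dihydroxy-3-[(2S)-5,7-dihydroxy-2-(4-hydroxyphenyl)-4-oxochroman-8-yl]chroman-4-one (target)
Conditions: H2 (1 atm), Pd/C (10%), EtOAc/MeOH, rt; reversed-phase HPLC (0.1% HCO2H)
Reagents that add atoms: none
Why: Hydrogenolysis of the six aryl benzyl ethers under neutral conditions; aryl ketones and the cyclic benzylic C–O bonds of flavanones are expected to survive at atmospheric pressure, and the absence of base keeps C3 and C2 from epimerising.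

## Compound list

1 | 2,4,6-trihydroxyacetophenone | CC(=O)c1c(O)cc(O)cc1O | starting material
2 | 1-[2,4-bis(benzyloxy)-6-hydroxyphenyl]ethanone | CC(=O)c1c(O)cc(OCc2ccccc2)cc1OCc1ccccc1 | intermediate
3 | 3,4-dihydroxybenzaldehyde | O=Cc1ccc(O)c(O)c1 | starting material
4 | 3-hydroxy-4-(methoxymethoxy)benzaldehyde | COCOc1ccc(C=O)cc1O | intermediate
5 | 3-(benzyloxy)-4-(methoxymethoxy)benzaldehyde | COCOc1ccc(C=O)cc1OCc1ccccc1 | intermediate
6 | (E)-1-[2,4-bis(benzyloxy)-6-hydroxyphenyl]-3-[3-(benzyloxy)-4-(methoxymethoxy)phenyl]prop-2-en-1-one | O=C(/C=C/c1ccc(OCOC)c(OCc2ccccc2)c1)c1c(O)cc(OCc2ccccc2)cc1OCc1ccccc1 | intermediate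
7 | (E)-1-[2,4-bis(benzyloxy)-6-hydroxyphenyl]-3-[3-(benzyloxy)-4-hydroxyphenyl]prop-2-en-1-one | O=C(/C=C/c1ccc(O)c(OCc2ccccc2)c1)c1c(O)cc(OCc2ccccc2)cc1OCc1ccccc1 | intermediate
8 | (2S)-naringenin | O=C1C[C@@H](c2ccc(O)cc2)Oc2cc(O)cc(O)c12 | starting material
9 | (2S)-7-(benzyloxy)-2-[4-(benzyloxy)phenyl]-5-hydroxychroman-4-one | O=C1C[C@@H](c2ccc(OCc3ccccc3)cc2)Oc2cc(OCc3ccccc3)cc(O)c12 | intermediate
10 | quinone methide: (2S)-7-(benzyloxy)-2-[4-(benzyloxy)phenyl]-8-{1-[3-(benzyloxy)-4-oxocyclohexa-2,5-dien-1-ylidene]-3-[2,4-bis(benzyloxy)-6-hydroxyphenyl]-3-oxopropan-2-yl}-5-hydroxychroman-4-one, coupled carbon with the spatial arrangement of C3 in 11 | O=C1C[C@@H](c2ccc(OCc3ccccc3)cc2)Oc2c1c(O)cc(OCc1ccccc1)c2[C@@H](C=C1C=CC(=O)C(OCc2ccccc2)=C1)C(=O)c1c(O)cc(OCc2ccccc2)cc1OCc1ccccc1 | intermediate (not isolated)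
11 | (2R,3S)-5,7-bis(benzyloxy)-2-[3-(benzyloxy)-4-hydroxyphenyl]-3-{(2S)-7-(benzyloxy)-2-[4-(benzyloxy)phenyl]-5-hydroxy-4-oxochroman-8-yl}chroman-4-one (2,3-trans) | O=C1C[C@@H](c2ccc(OCc3ccccc3)cc2)Oc2c1c(O)cc(OCc1ccccc1)c2[C@@H]1C(=O)c2c(OCc3ccccc3)cc(OCc3ccccc3)cc2O[C@H]1c1ccc(O)c(OCc2ccccc2)c1 | intermediate
12 | (2R,3S)-5,7-bis(benzyloxy)-2-[3,4-bis(benzyloxy)phenyl]-3-{(2S)-7-(benzyloxy)-2-[4-(benzyloxy)phenyl]-5-hydroxy-4-oxochroman-8-yl}chroman-4-one (2,3-trans) | O=C1C[C@@H](c2ccc(OCc3ccccc3)cc2)Oc2c1c(O)cc(OCc1ccccc1)c2[C@@H]1C(=O)c2c(OCc3ccccc3)cc(OCc3ccccc3)cc2O[C@H]1c1ccc(OCc2ccccc2)c(OCc2ccccc2)c1 | intermediate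
13 | dilithium salt of 12: lithium C3=C4 enolate and lithium 5''-phenoxide, C2 spatially unchanged | O=C1C[C@@H](c2ccc(OCc3ccccc3)cc2)Oc2c1c(O[Li])cc(OCc1ccccc1)c2C1=C(O[Li])c2c(OCc3ccccc3)cc(OCc3ccccc3)cc2O[C@H]1c1ccc(OCc2ccccc2)c(OCc2ccccc2)c1 | intermediate (not isolated)
14 | (2R,3R)-5,7-bis(benzyloxy)-2-[3,4-bis(benzyloxy)phenyl]-3-{(2S)-7-(benzyloxy)-2-[4-(benzyloxy)phenyl]-5-hydroxy-4-oxochroman-8-yl}chroman-4-one (2,3-cis) | O=C1C[C@@H](c2ccc(OCc3ccccc3)cc2)Oc2c1c(O)cc(OCc1ccccc1)c2[C@H]1C(=O)c2c(OCc3ccccc3)cc(OCc3ccccc3)cc2O[C@H]1c1ccc(OCc2ccccc2)c(OCc2ccccc2)c1 | intermediate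
15 | (2R,3R)-2-(3,4-dihydroxyphenyl)-5,7-dihydroxy-3-[(2S)-5,7-dihydroxy-2-(4-hydroxyphenyl)-4-oxochroman-8-yl]chroman-4-one | O=C1C[C@@H](c2ccc(O)cc2)Oc2c1c(O)cc(O)c2[C@H]1C(=O)c2c(O)cc(O)cc2O[C@H]1c1ccc(O)c(O)c1 | target

## Step count and least certain steps

Total: 10 steps. Longest linear sequence: 8 steps (steps 2, 3, 4, 5, 7, 8, 9, 10, from 3 to 15).

**Step 7 (key step, proposed new method).**
- What may go wrong: dimerisation of the chalcone radical through its α-carbon and ring B outruns the cross-coupling, because ring D of 9 is not oxidised and must accept a stabilised radical. Attack may also go to C6''. The guaiacyl phenol of the product may be oxidised further. The two trans diastereomers differ only in their relation to the remote C2'' and may separate poorly; in that case separation is deferred to 12 or 14.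
- Fallback with known chemistry, from 2 and 9 to 12: Riley oxidation of 2 (SeO2, dioxane/water, 90 °C) would give the arylglyoxal 2-[2,4-bis(benzyloxy)-6-hydroxyphenyl]-2-oxoacetaldehyde F1. Acid-catalysed Friedel–Crafts hydroxyalkylation of 9 with F1 (TsOH cat., CH2Cl2, rt) at C8'' would give the α-hydroxy ketone (2S)-7-(benzyloxy)-2-[4-(benzyloxy)phenyl]-5-hydroxy-8-{2-[2,4-bis(benzyloxy)-6-hydroxyphenyl]-1-hydroxy-2-oxoethyl}chroman-4-one F2 as both carbinol epimers. Reductive removal of the α-hydroxyl (Zn, AcOH, 50 °C) would give the deoxybenzoin (2S)-7-(benzyloxy)-2-[4-(benzyloxy)phenyl]-5-hydroxy-8-{2-[2,4-bis(benzyloxy)-6-hydroxyphenyl]-2-oxoethyl}chroman-4-one F3. Condensation of F3 with commercial 3,4-bis(benzyloxy)benzaldehyde (piperidine, EtOH, reflux) closes ring C by aldol condensation and oxa-Michael addition, the classical route from 2-hydroxydeoxybenzoins to 2,3-diarylchromanones. This should give the thermodynamic 2,3-trans pair, from which 12 is separated. The sequence replaces steps 7 and 8 and makes steps 2 to 5 unnecessary.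

**Step 9 (C3 inversion).**
- What may go wrong: β-elimination of the ring A aryloxide from the enolate opens ring C; deprotonation at the crowded C3 is incomplete at −78 °C; the protonation face is poorly discriminated; or the product re-equilibrates to trans during work-up.
- Fallback, from 12 to 14: soft enolisation (TBSOTf, Et3N, CH2Cl2, 0 °C) to the isolable C4 tert-butyldimethylsilyl enol ether of 12 silylated also at O5'' F4. F4 is then protodesilylated with fluoride in the presence of the proton donor (Bu4NF/AcOH, THF, −78 °C), which releases the enol and protonates it kinetically while removing the O5'' silyl group. This replaces a strongly basic lithium enolate by an isolated neutral enol derivative.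

**Step 10 (global debenzylation).**
- What may go wrong: loss of the cis relation by epimerisation on the catalyst surface or during isolation once the 4'-hydroxyl is free (ring opening through a quinone methide), and reductive cleavage of the benzylic C2–O1 bonds on long exposure.
- Fallback, from 14 to 15 without a new intermediate: Lewis acid debenzylation with BCl3 and pentamethylbenzene as benzyl cation scavenger (CH2Cl2, −78 °C), a non-reductive, acidic cleavage in which enolisation is slow.

**Step 5 (unmasking of the chalcone phenol).**
- What may go wrong: acid-catalysed oxa-Michael closure of the 2'-hydroxychalcone to the flavanone competes with acetal cleavage.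
- Fallback, from 5 to 7: the acetal is cleaved at the aldehyde stage (HCl, MeOH, rt) to 3-(benzyloxy)-4-hydroxybenzaldehyde F5. F5 is condensed with 2 as its phenoxide under forcing Claisen–Schmidt conditions (KOH 60% aq., EtOH, 40 °C, long reaction time), so that the chalcone never meets acid; the price is a slower condensation.

## Further compounds

F1 | step 7 | 2-[2,4-bis(benzyloxy)-6-hydroxyphenyl]-2-oxoacetaldehyde | O=CC(=O)c1c(O)cc(OCc2ccccc2)cc1OCc1ccccc1
F2 | step 7 | (2S)-7-(benzyloxy)-2-[4-(benzyloxy)phenyl]-5-hydroxy-8-{2-[2,4-bis(benzyloxy)-6-hydroxyphenyl]-1-hydroxy-2-oxoethyl}chroman-4-one (both carbinol epimers) | O=C1C[C@@H](c2ccc(OCc3ccccc3)cc2)Oc2c1c(O)cc(OCc1ccccc1)c2C(O)C(=O)c1c(O)cc(OCc2ccccc2)cc1OCc1ccccc1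
F3 | step 7 | (2S)-7-(benzyloxy)-2-[4-(benzyloxy)phenyl]-5-hydroxy-8-{2-[2,4-bis(benzyloxy)-6-hydroxyphenyl]-2-oxoethyl}chroman-4-one | O=C1C[C@@H](c2ccc(OCc3ccccc3)cc2)Oc2c1c(O)cc(OCc1ccccc1)c2CC(=O)c1c(O)cc(OCc2ccccc2)cc1OCc1ccccc1
F4 | step 9 | C4 tert-butyldimethylsilyl enol ether of 12 with O5'' tert-butyldimethylsilyl ether, C2 and C2'' unchanged | O=C1C[C@@H](c2ccc(OCc3ccccc3)cc2)Oc2c1c(O[Si](C)(C)C(C)(C)C)cc(OCc1ccccc1)c2C1=C(O[Si](C)(C)C(C)(C)C)c2c(OCc3ccccc3)cc(OCc3ccccc3)cc2O[C@H]1c1ccc(OCc2ccccc2)c(OCc2ccccc2)c1
F0 | step 10 | none | none
F5 | step 5 | 3-(benzyloxy)-4-hydroxybenzaldehyde | O=Cc1ccc(O)c(OCc2ccccc2)c1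
A1 | alternative 1 | 1-[4-(benzyloxy)-2,6-bis(tert-butyldimethylsilyloxy)phenyl]-2-diazoethanone | [N-]=[N+]=CC(=O)c1c(O[Si](C)(C)C(C)(C)C)cc(OCc2ccccc2)cc1O[Si](C)(C)C(C)(C)C
A2 | alternative 1 | (2S)-5,7-bis(benzyloxy)-2-[4-(benzyloxy)phenyl]chroman-4-one | O=C1C[C@@H](c2ccc(OCc3ccccc3)cc2)Oc2cc(OCc3ccccc3)cc(OCc3ccccc3)c12
A3 | alternative 1 | 3,4-bis(benzyloxy)benzaldehyde | O=Cc1ccc(OCc2ccccc2)c(OCc2ccccc2)c1
A4 | alternative 1 | anti β-hydroxy ketone carrying rings A and B and all of unit 2 on C3 | O=C1C[C@@H](c5ccc(OCc9ccccc9)cc5)Oc2c1c(OCc9ccccc9)cc(OCc9ccccc9)c2[C@H]([C@H](O)c5ccc(OCc9ccccc9)c(OCc9ccccc9)c5)C(=O)c1c(O[Si](C)(C)C(C)(C)C)cc(OCc9ccccc9)cc1O[Si](C)(C)C(C)(C)C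
A5 | alternative 2 | α-aryl-α-diazoketone: 2-diazo-2-[(2S)-tris(tert-butyldimethylsilyl)naringenin-8-yl]-1-{2,4,6-tris[3,4-bis(benzyloxy)benzyloxy]phenyl}ethanone | O=C1C[C@@H](c2ccc(O[Si](C)(C)C(C)(C)C)cc2)Oc2c1c(O[Si](C)(C)C(C)(C)C)cc(O[Si](C)(C)C(C)(C)C)c2C(=[N+]=[N-])C(=O)c1c(OCc2ccc(OCc3ccccc3)c(OCc3ccccc3)c2)cc(OCc2ccc(OCc3ccccc3)c(OCc3ccccc3)c2)cc1OCc1ccc(OCc2ccccc2)c(OCc2ccccc2)c1
A6 | alternative 2 | cis-2,3-disubstituted chromanone with silyl ethers on unit 2 and benzyl-type ethers on unit 1 | O=C1C[C@@H](c5ccc(O[Si](C)(C)C(C)(C)C)cc5)Oc2c1c(O[Si](C)(C)C(C)(C)C)cc(O[Si](C)(C)C(C)(C)C)c2[C@H]1C(=O)c2c(OCc3ccc(OCc9ccccc9)c(OCc9ccccc9)c3)cc(OCc3ccc(OCc9ccccc9)c(OCc9ccccc9)c3)cc2O[C@H]1c5ccc(OCc9ccccc9)c(OCc9ccccc9)c5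
A7 | alternative 3 | open bis-chalcone: α-aryl 2'-hydroxychalcone whose α-aryl group is ring D of a second 2'-hydroxychalcone | O=C(/C=C/c1ccc(OCc2ccccc2)cc1)c1c(OCc2ccccc2)cc(O)c(c1O)C(=Cc1ccc(OCc2ccccc2)c(OCc2ccccc2)c1)C(=O)c1c(O)cc(OCc2ccccc2)cc1OCc1ccccc1
A8 | alternative 3 | hexa-O-benzyl ether of the target with free 7''-hydroxyl | O=C1C[C@@H](c5ccc(OCc9ccccc9)cc5)Oc2c1c(OCc9ccccc9)cc(O)c2[C@H]1C(=O)c2c(OCc9ccccc9)cc(OCc9ccccc9)cc2O[C@H]1c5ccc(OCc9ccccc9)c(OCc9ccccc9)c5
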